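**Plan**

1. The linker bond C11–C12 is cut first. Both C15 halves have the same absolute configuration and differ only in C7=C8 versus the saturated C14–C15, so both come from one bicyclic alcohol, 19.
2. In 19, C9–C11 is cut (a [2,3] shift from a 7β allylic alcohol, itself made from the C9 enone by epoxidation and Wharton transposition), then ring A at C3–C4, then the two substituents on C10.
3. Enabling feature: ring B with its C8 methyl, C7=C8 and C9 is the 2-methylcyclohexenone of carvone. The gem-dimethyl carbon C4 on C5, next to the C3 carbinol, is carvone's isopropenyl carbon, so a tertiary C4 radical and a C3 aldehyde close ring A.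
4. Forward: ring B is bought; C10 is made quaternary (allyl, then methyl); the allyl arm becomes the aldehyde; ring A closes by radical cyclization; C11 is installed; the material is split into a sulfone (left) and a hydrogenated aldehyde (right); the halves are joined by Julia–Kocienski olefination, diimide reduction and desilylation.
5. Stereochemistry: C5/C17 from (S)-carvone; C10/C18 by alkylation anti to isopropenyl; the cis ring fusion from the cis tether; C3/C21 from the chair transition state of the cyclization; C9/C13 by suprafacial [2,3] transfer from the 7β oxygen; C14 by hydroxyl-directed hydrogenation.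

Key step: step 5

Numbering: C1–C10 is the left decalin (ring A = C1–C5, C10; ring B = C5–C10), C11–C12 the linker, C13–C22 the right decalin (ring C = C13–C18; ring D = C17–C22). Intermediates carry the numbers of the target carbons they become; in carvone C5 bears isopropenyl, C7=C8 is the alkene, C9 the ketone and C10 the α′ carbon. β is the face of a decalin that carries its angular methyl (on C10 or C18); α is the opposite face. In these terms the target is 3α-OH, 5β-H, 9α-H, 10β-CH3, 13α-H, 14α-CH3, 17β-H, 18β-CH3, 21α-OH.

Assumption: (S)-carvone, allyl bromide, iodomethane and tributyl(iodomethyl)stannane are purchased; reagents are taken to reach ring B of the cis-fused bicycles on the β face, away from the ring A carbon C4 on C5.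

**Route**

Step 1
Reactants: 1 (S)-carvone; 2 allyl bromide
Product: 4 10-allylcarvone (C10 epimers; allyl trans to isopropenyl expected to predominate), via lithium dienolate 3 (not isolated)
Conditions: LiN(iPr)2, THF, −78 °C; then allyl bromide, −78 to 0 °C
Reagents that add atoms: allyl bromide 2 (C=CCBr)
Why: Kinetic deprotonation of the enone at the α′ carbon C10 gives the cross-conjugated lithium dienolate, whose C-allylation (enolate alkylation) is reliable; the new C10 centre does not matter because it is planarized again in step 2.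

Step 2
Reactants: 4 10-allylcarvone; 5 iodomethane
Product: 7 10α-allyl-10β-methylcarvone, via lithium enolate 6 (not isolated)
Conditions: LiN(iPr)2, THF, −78 to −20 °C; then MeI, −78 °C to rt
Reagents that add atoms: iodomethane 5 (CI)
Why: Enolate alkylation of the re-formed tetrasubstituted enolate, in which iodomethane approaches C10 anti to the isopropenyl group on the neighbouring C5, so the methyl ends up β (trans to isopropenyl) and the allyl arm α (cis to it), which fixes the quaternary centre.

Step 3
Reactants: 7 10α-allyl-10β-methylcarvone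
Product: 9 10α-(3-hydroxypropyl)-10β-methylcarvone, via alkyldisiamylborane 8 (not isolated)
Conditions: (3-methylbutan-2-yl)2BH (from BH3·SMe2 and 2-methylbut-2-ene), THF, 0 °C; then NaBO3·4H2O, H2O, rt
Reagents that add atoms: sodium perborate ([Na+].[Na+].O[B-]1(O)OO[B-](O)(O)OO1)
Why: Brown hydroboration–oxidation, in which the bulky dialkylborane adds anti-Markovnikov to the monosubstituted allyl alkene much faster than to the ring-bound 1,1-disubstituted isopropenyl group or the electron-poor enone, and perborate oxidizes the C–B bond without epoxidizing the enone; no stereocentre is formed.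

Step 4
Reactants: 9 10α-(3-hydroxypropyl)-10β-methylcarvone
Product: 10 10α-(3-oxopropyl)-10β-methylcarvone (keto aldehyde)
Conditions: Dess–Martin periodinane, CH2Cl2, 0 °C to rt
Reagents that add atoms: none
Why: Dess–Martin oxidation of a primary alcohol stops at the aldehyde under near-neutral conditions that leave the enone, the isopropenyl group and the quaternary centre untouched.

Step 5
Reactants: 10 10α-(3-oxopropyl)-10β-methylcarvone
Product: 11 cis-fused 3α-hydroxy-4,4,8,10β-tetramethyl-5β-H-Δ7-octalin-9-one (rings A and B)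
Conditions: Fe(acac)3 (30 mol %), PhSiH3 (2.5 equiv), degassed EtOH, 0.02 M, 60 °C
Reagents that add atoms: none
Why: An iron hydride formed from Fe(acac)3 and PhSiH3 passes a hydrogen atom to the CH2 terminus of the isopropenyl group, the resulting tertiary C4 radical adds to the aldehyde carbon C3, and the alkoxy radical is reduced by divalent iron and protonated by ethanol. The closest known reaction type is the iron-mediated hydrogen-atom-transfer cyclization of alkene-tethered ketones to cis-fused bicyclic alcohols; an aldehyde acceptor is the less charted variant of it. Ring A closes in a 6-exo-trig mode onto the carbonyl group, forming C3–C4, and it can only be cis-fused because the isopropenyl group on C5 and the oxopropyl arm on C10 lie on the same face. The new stereocentre C3 is controlled by a chair-like transition state with the carbonyl oxygen pseudo-equatorial, which places the hydroxyl α, anti to H5; because the addition is reversible, the less hindered equatorial alkoxy radical should also be the one that is reduced. The step needs hydrogen-atom transfer to the electron-rich 1,1-disubstituted alkene in the presence of the enone, which the substrate secures because the electron-poor trisubstituted C7=C8 bond reacts far more slowly and no ring of workable size can form from C4 to C7, C8 or C9. Dilution and excess silane favour capture of the alkoxy radical over its β-scission.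

Step 6
Reactants: 11 cis-fused 3α-hydroxy enone
Product: 12 3α-(tert-butyldimethylsilyloxy)-4,4,8,10β-tetramethyl-5β-H-Δ7-octalin-9-one
Conditions: TBSOTf, 2,6-lutidine, CH2Cl2, −78 to 0 °C
Reagents that add atoms: tert-butyldimethylsilyl triflate (CC(C)(C)[Si](C)(C)OS(=O)(=O)C(F)(F)F)
Why: Silyl triflate silylation is the standard protection of a secondary alcohol flanked by a quaternary carbon, and the weak pyridine base does not enolize the enone.

Step 7
Reactants: 12 silyl ether enone
Product: 13 7β,8β-epoxy-3α-(tert-butyldimethylsilyloxy)-4,4,8,10β-tetramethyl-5β-H-decalin-9-one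
Conditions: 30% aq. H2O2, NaOH, MeOH, 0 °C
Reagents that add atoms: hydrogen peroxide (OO)
Why: Weitz–Scheffer nucleophilic epoxidation of a 2-methylcyclohexenone, in which hydroperoxide adds axially to C7 on the face anti to the C4 substituent on C5 (the selectivity known for carvone itself), so the epoxide is 7β,8β.

Step 8
Reactants: 13 epoxy ketone
Product: 15 3α-(tert-butyldimethylsilyloxy)-4,4,8,10β-tetramethyl-5β-H-Δ8-octalin-7β-ol, via epoxy hydrazone 14 (not isolated)
Conditions: N2H4·H2O, AcOH, MeOH, 0 °C to rt
Reagents that add atoms: none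
Why: Wharton transposition, in which the hydrazone of the epoxy ketone opens the epoxide and loses N2, moving the alkene to C8=C9 while the C7–O bond, and with it the 7β configuration, is untouched.

Step 9
Reactants: 15 7β allylic alcohol; 16 tributyl(iodomethyl)stannane
Product: 17 7β-(tributylstannylmethoxy) ether of 15
Conditions: KH, 18-crown-6 (cat.), THF, 0 °C; then Bu3SnCH2I, rt
Reagents that add atoms: tributyl(iodomethyl)stannane 16 (CCCC[Sn](CCCC)(CCCC)CI)
Why: Williamson etherification of the potassium alkoxide with the reactive iodomethylstannane takes place at oxygen and leaves C7 unchanged.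

Step 10
Reactants: 17 stannylmethyl ether
Product: 19 3α-(tert-butyldimethylsilyloxy)-9β-(hydroxymethyl)-4,4,8,10β-tetramethyl-5β,9α-H-Δ7-octalin, via lithiomethyl ether 18 (not isolated)
Conditions: n-BuLi, THF, −78 °C; aqueous work-up
Reagents that add atoms: none
Why: Wittig–Still [2,3] sigmatropic rearrangement, in which tin–lithium exchange gives the α-alkoxy carbanion that is delivered suprafacially from the 7β oxygen to C9 through a five-membered envelope, setting C9–C11 β (H9 α) and re-forming C7=C8 with its C8 methyl.

Step 11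
Reactants: 19 homoallylic alcohol
Product: 20 C11 (1-phenyl-1H-tetrazol-5-yl) sulfide of 19
Conditions: 1-phenyl-1H-tetrazole-5-thiol, PPh3, DIAD, THF, 0 °C to rt
Reagents that add atoms: 1-phenyl-1H-tetrazole-5-thiol (Sc1nnnn1-c1ccccc1)
Why: Mitsunobu thioetherification of a primary alcohol with the acidic tetrazole thiol touches no stereocentre.

Step 12
Reactants: 20 tetrazolyl sulfide
Product: 21 C11 (1-phenyl-1H-tetrazol-5-yl) sulfone (left half)
Conditions: (NH4)6Mo7O24·4H2O (10 mol %), 30% aq. H2O2, EtOH, 0 °C to rt
Reagents that add atoms: hydrogen peroxide (OO)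
Why: Molybdate-catalysed peroxide oxidation takes a sulfide to the sulfone much faster than it epoxidizes an unactivated trisubstituted alkene.

Step 13
Reactants: 19 homoallylic alcohol
Product: 22 right-half alcohol, 21α-(tert-butyldimethylsilyloxy)-13β-(hydroxymethyl)-14α,18β,22,22-tetramethyl-13α,14β,17β-H-decalin
Conditions: [Ir(cod)(PCy3)(py)]PF6 (5 mol %), H2 (1 atm), CH2Cl2, rt
Reagents that add atoms: none
Why: Hydroxyl-directed homogeneous hydrogenation, in which the cationic iridium catalyst binds the C12 hydroxyl and delivers both hydrogens to the β face of the ring alkene (C14=C15 in right-half numbering), so H14 is β and the C14 methyl α, trans to the C13 arm.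

Step 14
Reactants: 22 right-half alcohol
Product: 23 right-half aldehyde (C12 formyl on C13)
Conditions: Dess–Martin periodinane, CH2Cl2, 0 °C to rt
Reagents that add atoms: none
Why: Dess–Martin oxidation under near-neutral conditions gives the α-branched aldehyde without epimerizing C13.

Step 15
Reactants: 21 left-half sulfone; 23 right-half aldehyde
Product: 25 (11E)-alkene, 3α,21α-bis(tert-butyldimethylsilyl) ether, via potassium sulfonyl carbanion 24 (not isolated)
Conditions: KN(SiMe3)2, DME, −60 °C; then 23, −60 °C to rt
Reagents that add atoms: none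
Why: Julia–Kocienski olefination, in which the metallated tetrazolyl sulfone adds to the aldehyde and the adduct collapses by Smiles rearrangement with loss of SO2 and the tetrazolone to the C11=C12 alkene; the geometry is irrelevant and C9 and C13 are not touched at low temperature.

Step 16
Reactants: 25 (11E)-alkene
Product: 26 3α,21α-bis(tert-butyldimethylsilyl) ether of the target
Conditions: p-toluenesulfonyl hydrazide, NaOAc, DME/H2O, reflux
Reagents that add atoms: none
Why: Diimide reduction is selective for the 1,2-disubstituted C11=C12 bond over the trisubstituted C7=C8 bond and, as a metal-free concerted syn transfer of two hydrogens, cannot isomerize the ring alkene.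

Step 17
Reactants: 26 bis-silyl ether
Product: 27 target diol
Conditions: Bu4NF, THF, 60 °C
Reagents that add atoms: none
Why: Fluoride-mediated desilylation frees the C3 and C21 alcohols without affecting the alkene or any stereocentre.

**Compound list**

1 | (S)-carvone | CC1=CC[C@H](C(C)=C)CC1=O | starting material
2 | allyl bromide | C=CCBr | starting material
3 | lithium dienolate of 1 (O–C9=C10) | CC1=CC[C@H](C(C)=C)C=C1[O-].[Li+] | intermediate (not isolated)
4 | 10-allylcarvone (C10 epimers; major epimer drawn, allyl trans to isopropenyl) | CC1=CC[C@H](C(C)=C)[C@@H](CC=C)C1=O | intermediate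
5 | iodomethane | CI | starting material
6 | lithium enolate of 4 | CC1=CC[C@H](C(C)=C)C(CC=C)=C1[O-].[Li+] | intermediate (not isolated)
7 | 10α-allyl-10β-methylcarvone | CC1=CC[C@H](C(C)=C)[C@](C)(CC=C)C1=O | intermediate
8 | [3-(10β-methylcarvon-10-yl)propyl]bis(3-methylbutan-2-yl)borane | CC1=CC[C@H](C(C)=C)[C@](C)(CCCB(C(C)C(C)C)C(C)C(C)C)C1=O | intermediate (not isolated)
9 | 10α-(3-hydroxypropyl)-10β-methylcarvone | CC1=CC[C@H](C(C)=C)[C@](C)(CCCO)C1=O | intermediate
10 | 10α-(3-oxopropyl)-10β-methylcarvone | CC1=CC[C@H](C(C)=C)[C@](C)(CCC=O)C1=O | intermediate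
11 | cis-fused 3α-hydroxy-4,4,8,10β-tetramethyl-5β-H-Δ7-octalin-9-one | CC1=CC[C@@H]2C(C)(C)[C@H](O)CC[C@]2(C)C1=O | intermediate
12 | 3α-tert-butyldimethylsilyl ether of 11 | CC1=CC[C@@H]2C(C)(C)[C@H](O[Si](C)(C)C(C)(C)C)CC[C@]2(C)C1=O | intermediate
13 | 7β,8β-epoxide of 12 | C[C@]12O[C@H]1C[C@@H]3C(C)(C)[C@H](O[Si](C)(C)C(C)(C)C)CC[C@]3(C)C2=O | intermediate
14 | C9 hydrazone of 13 | C[C@]12O[C@H]1C[C@@H]3C(C)(C)[C@H](O[Si](C)(C)C(C)(C)C)CC[C@]3(C)C2=NN | intermediate (not isolated)
15 | 3α-silyloxy-4,4,8,10β-tetramethyl-5β-H-Δ8-octalin-7β-ol | CC1=C[C@@]2(C)CC[C@@H](O[Si](C)(C)C(C)(C)C)C(C)(C)[C@H]2C[C@@H]1O | intermediate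
16 | tributyl(iodomethyl)stannane | CCCC[Sn](CCCC)(CCCC)CI | starting material
17 | 7β-(tributylstannylmethoxy) ether of 15 | CC1=C[C@@]2(C)CC[C@@H](O[Si](C)(C)C(C)(C)C)C(C)(C)[C@H]2C[C@@H]1OC[Sn](CCCC)(CCCC)CCCC | intermediate
18 | 7β-(lithiomethoxy) ether of 15 | CC1=C[C@@]2(C)CC[C@@H](O[Si](C)(C)C(C)(C)C)C(C)(C)[C@H]2C[C@@H]1OC[Li] | intermediate (not isolated)
19 | 3α-silyloxy-9β-(hydroxymethyl)-4,4,8,10β-tetramethyl-5β,9α-H-Δ7-octalin | CC1=CC[C@@H]2C(C)(C)[C@H](O[Si](C)(C)C(C)(C)C)CC[C@]2(C)[C@H]1CO | intermediate
20 | C11 (1-phenyl-1H-tetrazol-5-yl) sulfide of 19 | CC1=CC[C@@H]2C(C)(C)[C@H](O[Si](C)(C)C(C)(C)C)CC[C@]2(C)[C@H]1CSc1nnnn1-c1ccccc1 | intermediate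
21 | C11 (1-phenyl-1H-tetrazol-5-yl) sulfone (left half) | CC1=CC[C@@H]2C(C)(C)[C@H](O[Si](C)(C)C(C)(C)C)CC[C@]2(C)[C@H]1CS(=O)(=O)c1nnnn1-c1ccccc1 | intermediate
22 | right-half alcohol: 21α-silyloxy-13β-(hydroxymethyl)-14α,18β,22,22-tetramethyl-13α,14β,17β-H-decalin | C[C@@H]1CC[C@@H]2C(C)(C)[C@H](O[Si](C)(C)C(C)(C)C)CC[C@]2(C)[C@H]1CO | intermediate
23 | right-half aldehyde (C12 formyl) | C[C@@H]1CC[C@@H]2C(C)(C)[C@H](O[Si](C)(C)C(C)(C)C)CC[C@]2(C)[C@H]1C=O | intermediate
24 | potassium C11 carbanion of 21 | CC1=CC[C@@H]2C(C)(C)[C@H](O[Si](C)(C)C(C)(C)C)CC[C@]2(C)[C@H]1[CH-]S(=O)(=O)c1nnnn1-c1ccccc1.[K+] | intermediate (not isolated)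
25 | (11E)-alkene, 3α,21α-bis-silyl ether | CC1=CC[C@@H]2C(C)(C)[C@H](O[Si](C)(C)C(C)(C)C)CC[C@]2(C)[C@H]1/C=C/[C@H]1[C@H](C)CC[C@@H]2C(C)(C)[C@H](O[Si](C)(C)C(C)(C)C)CC[C@@]21C | intermediate
26 | 3α,21α-bis(tert-butyldimethylsilyl) ether of the target | CC1=CC[C@@H]2C(C)(C)[C@H](O[Si](C)(C)C(C)(C)C)CC[C@]2(C)[C@H]1CC[C@H]1[C@H](C)CC[C@@H]2C(C)(C)[C@H](O[Si](C)(C)C(C)(C)C)CC[C@@]21C | intermediate
27 | target diol CNP0194061.2 | CC1=CC[C@@H]2C(C)(C)[C@H](O)CC[C@]2(C)[C@H]1CC[C@H]1[C@H](C)CC[C@@H]2C(C)(C)[C@H](O)CC[C@@]21C | target

**Count**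

Total step count: 17. Longest linear sequence: 15 steps (steps 1–10, then 11–12 or 13–14, then 15–17).

**Steps most likely to fail**

Step 5. The alkoxy radical may fragment back to the open tertiary radical faster than it is reduced, so that plain reduction of the isopropenyl group takes over; facial control at C3 may also be incomplete. The fallback sets out from 9 and returns at 11. HBr in AcOH/CH2Cl2 at 0 °C adds across the isopropenyl group to give the tertiary bromo alcohol F1, and Dess–Martin oxidation gives the bromo aldehyde F2. Bu3SnH with Et3B and air in toluene forms the same C4 radical by bromine abstraction, and the alkoxy radical from the 6-exo closure is quenched by the stannane, giving 11, possibly mixed with its 3β-hydroxy epimer F3. Whatever the composition, Dess–Martin oxidation to the 3,9-dione F4 and NaBH4 in MeOH/CH2Cl2 at −78 °C should converge on 11: hydride attacks the unconjugated C3 ketone from the β face (that of H5) and spares the hindered enone. The same oxidation and reduction would correct C3 if step 5 itself gave the epimer.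

Step 8. Hydrazine may condense too slowly with a ketone flanked by two fully substituted carbons, letting direct epoxide opening or over-reduction compete; the [2,3] shift of step 10 depends on this alcohol. The fallback sets out from 12 and returns at 19. LiCH2OCH2OCH3 (from tributyl[(methoxymethoxy)methyl]stannane and n-BuLi, THF, −78 °C) adds 1,2 to the C9 ketone to give the tertiary allylic alcohol F5. Pyridinium chlorochromate in CH2Cl2 effects oxidative allylic transposition to the C7 enone F6, whose C8=C9 bond carries C11. p-Toluenesulfonyl hydrazide gives the tosylhydrazone F7. Catecholborane, then NaOAc·3H2O at reflux, reduces it with alkene transposition: hydride enters C7 on the β face and the allylic diazene passes its hydrogen suprafacially to C9 on the α face, giving the methoxymethyl ether F8 with C11 β and C7=C8 restored. Me2BBr in CH2Cl2 at −78 °C then frees 19.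

Step 15. The β-branched sulfonyl carbanion may add sluggishly to the neopentyl-type aldehyde, so that enolization and epimerization at C13 compete; the selective diimide reduction of step 16 also depends on this alkene. The fallback sets out from 19, uses 23, and returns at 26. I2, PPh3 and imidazole convert 19 into the C11 iodide F9. t-BuLi (2 equiv) in Et2O at −78 °C gives the C11 alkyllithium F10, which adds to aldehyde 23 to give the C12 carbinol F11 (both C12 epimers are usable). NaH, CS2 and MeI give the xanthate F12, and Barton–McCombie deoxygenation (Bu3SnH, AIBN, toluene, 90 °C) gives 26 directly, so steps 15 and 16 are both bypassed.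

**Further compounds**

F1 | step 5 | 10α-(3-hydroxypropyl)-10β-methyl-5-(2-bromopropan-2-yl) enone (hydrobromide of 9) | CC1=CC[C@H](C(C)(C)Br)[C@](C)(CCCO)C1=O
F2 | step 5 | bromo aldehyde (hydrobromide of 10) | CC1=CC[C@H](C(C)(C)Br)[C@](C)(CCC=O)C1=O
F3 | step 5 | 3β-hydroxy epimer of 11 | CC1=CC[C@@H]2C(C)(C)[C@@H](O)CC[C@]2(C)C1=O
F4 | step 5 | cis-fused 4,4,8,10β-tetramethyl-5β-H-Δ7-octalin-3,9-dione | CC1=CC[C@@H]2C(C)(C)C(=O)CC[C@]2(C)C1=O
F5 | step 8 | 9-hydroxy-9-[(methoxymethoxy)methyl] adduct of 12 (C9 epimers) | CC1=CC[C@@H]2C(C)(C)[C@H](O[Si](C)(C)C(C)(C)C)CC[C@]2(C)C1(O)COCOC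
F6 | step 8 | 3α-silyloxy-9-[(methoxymethoxy)methyl]-4,4,8,10β-tetramethyl-5β-H-Δ8-octalin-7-one | CC1=C(COCOC)[C@@]2(C)CC[C@@H](O[Si](C)(C)C(C)(C)C)C(C)(C)[C@H]2CC1=O
F7 | step 8 | C7 p-toluenesulfonylhydrazone of F6 | CC1=C(COCOC)[C@@]2(C)CC[C@@H](O[Si](C)(C)C(C)(C)C)C(C)(C)[C@H]2CC1=NNS(=O)(=O)c1ccc(C)cc1
F8 | step 8 | C11 methoxymethyl ether of 19 | CC1=CC[C@@H]2C(C)(C)[C@H](O[Si](C)(C)C(C)(C)C)CC[C@]2(C)[C@H]1COCOC
F9 | step 15 | C11 iodide from 19 | CC1=CC[C@@H]2C(C)(C)[C@H](O[Si](C)(C)C(C)(C)C)CC[C@]2(C)[C@H]1CI
F10 | step 15 | C11 alkyllithium from F9 | CC1=CC[C@@H]2C(C)(C)[C@H](O[Si](C)(C)C(C)(C)C)CC[C@]2(C)[C@H]1C[Li]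
F11 | step 15 | 12-hydroxy derivative of 26 (C12 epimers) | CC1=CC[C@@H]2C(C)(C)[C@H](O[Si](C)(C)C(C)(C)C)CC[C@]2(C)[C@H]1CC(O)[C@H]1[C@H](C)CC[C@@H]2C(C)(C)[C@H](O[Si](C)(C)C(C)(C)C)CC[C@@]21C
F12 | step 15 | C12 S-methyl xanthate of F11 | CC1=CC[C@@H]2C(C)(C)[C@H](O[Si](C)(C)C(C)(C)C)CC[C@]2(C)[C@H]1CC(OC(=S)SC)[C@H]1[C@H](C)CC[C@@H]2C(C)(C)[C@H](O[Si](C)(C)C(C)(C)C)CC[C@@]21C
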